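The route rests on cutting the C16 chain between C2 and C3, counted from the ester oxygen. These two methylene carbons bear neither substituents nor stereochemistry, so their bond can be made as a C=C bond and then saturated. An allyl ester of 3-(3,4-dihydroxyphenyl)propanoic acid supplies O–CH2–CH=, and pentadec-1-ene supplies the remaining fourteen carbons. In one operation, olefin cross-metathesis followed by hydrogenation in the same flask joins the two fragments and delivers the saturated hexadecyl ester; the catechol ring stays unprotected throughout. The precursor comes from the commercial acid by a single Fischer esterification.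

Key step: step 2

Remark on the chemistry: the alkene 5 should form as an E/Z mixture; it is drawn as the E isomer expected to predominate, and both isomers give 6 on hydrogenation.

Step 1
Reactants: 1 3-(3,4-dihydroxyphenyl)propanoic acid; 2 allyl alcohol
Product: 3 allyl 3-(3,4-dihydroxyphenyl)propanoate
Conditions: p-TsOH·H2O (10 mol%), allyl alcohol (solvent), 80 °C, N2
Reagents that add atoms: none
Why: Fischer esterification, driven by the alcohol as solvent; phenols are not acylated under acid catalysis and the catechol is stable to acid under nitrogen.

Step 2
Reactants: 3 allyl 3-(3,4-dihydroxyphenyl)propanoate; 4 pentadec-1-ene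
Product: 6 hexadecyl 3-(3,4-dihydroxyphenyl)propanoate, via (E)-hexadec-2-enyl ester 5 (not isolated)
Conditions: (a) Hoveyda–Grubbs II (3 mol%), 4 (4 equiv), AcOH (10 mol%), CH2Cl2, 40 °C, Ar sparge; (b) PtO2 (5 mol%), H2 (1 atm), same flask, rt
Reagents that add atoms: none
Why: Olefin cross-metathesis (Chauvin mechanism) followed in the same flask by heterogeneous hydrogenation: the Ru carbene exchanges onto one terminal alkene, [2+2] cycloaddition with the other gives a ruthenacyclobutane, and cycloreversion releases ethene and the internal alkene 5, so the C2–C3 bond of the later hexadecyl chain is formed as a C=C bond that PtO2/H2 then saturates. The closest known reaction type is cross-metathesis of a primary allylic ester with a 1-alkene, combined with a one-pot Ru carbene/PtO2 hydrogenation. No ring is closed and no stereocentre is formed; the E/Z ratio of 5 is irrelevant because both isomers, and any positional isomers from double-bond migration in 5, converge on 6. The step needs cross- over homo-coupling, which the fourfold excess of 4 and removal of ethene should secure, since both partners are unhindered terminal alkenes whose homodimers re-enter the cycle; the hydrocarbon by-products, saturated in stage (b), should separate easily from the polar catechol ester. It also needs chemoselectivity: the neutral catechol should not displace chloride from Ru without base, acetic acid should suppress Ru–H-mediated double-bond migration in 4 before coupling (which would give chain-length homologues), and Pt at 1 atm in an aprotic solvent should reduce the alkene without hydrogenolysis of the allylic C–O bond or reduction of the arene.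

Compound list
1 | 3-(3,4-dihydroxyphenyl)propanoic acid | O=C(O)CCc1ccc(O)c(O)c1 | starting material
2 | allyl alcohol (prop-2-en-1-ol) | C=CCO | starting material
3 | allyl 3-(3,4-dihydroxyphenyl)propanoate | C=CCOC(=O)CCc1ccc(O)c(O)c1 | intermediate
4 | pentadec-1-ene | C=CCCCCCCCCCCCCC | starting material
5 | (E)-hexadec-2-en-1-yl 3-(3,4-dihydroxyphenyl)propanoate | CCCCCCCCCCCCC/C=C/COC(=O)CCc1ccc(O)c(O)c1 | intermediate
6 | hexadecyl 3-(3,4-dihydroxyphenyl)propanoate | CCCCCCCCCCCCCCCCOC(=O)CCc1ccc(O)c(O)c1 | target

Total step count: 2. Longest linear sequence: 2 steps (1 → 3 → 6).

Steps most likely to fail (the route has only two steps, so both are ranked):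

Step 2. Catalyst activity may be lost through binding of the catechol to ruthenium. Coupling may also stay statistical, the double bond of 4 may migrate before coupling and scramble the chain length, or the allylic C–O bond may be hydrogenolysed in the hydrogenation stage. The fallback abandons metathesis and forms the same C2–C3 bond directly as an sp3–sp3 bond by copper-catalysed alkyl–alkyl coupling. It sets out from 1. Fischer esterification with 2-bromoethanol (cat. TsOH, toluene, Dean–Stark) should give 2-bromoethyl 3-(3,4-dihydroxyphenyl)propanoate F1. Silylation of both phenols (TBSOTf, 2,6-lutidine, CH2Cl2, 0 °C) should give 2-bromoethyl 3-[3,4-bis(tert-butyldimethylsilyloxy)phenyl]propanoate F2. Slow addition of tetradecylmagnesium chloride to F2 with Li2CuCl4 (3 mol%) in THF/NMP at −20 to 0 °C should displace the primary bromide faster than the ester is attacked and give hexadecyl 3-[3,4-bis(tert-butyldimethylsilyloxy)phenyl]propanoate F3. Et3N·3HF in THF should then remove both silyl groups, and the fallback comes back to the route at 6.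

Step 1. Conversion may stall at the esterification equilibrium, or the hot acid may divert allyl alcohol into ether formation or C-allylation of the electron-rich ring. The fallback changes from acid-catalysed acyl substitution to O-alkylation of the carboxylate. It sets out from 1: KHCO3 (1.1 equiv) and allyl bromide in DMF at rt should alkylate only the carboxylate, because hydrogencarbonate does not deprotonate the phenols. It comes back to the route at 3 and makes no new compound.

Further compounds
F1 | step 2 | 2-bromoethyl 3-(3,4-dihydroxyphenyl)propanoate | O=C(CCc1ccc(O)c(O)c1)OCCBr
F2 | step 2 | 2-bromoethyl 3-[3,4-bis(tert-butyldimethylsilyloxy)phenyl]propanoate | CC(C)(C)[Si](C)(C)Oc1ccc(CCC(=O)OCCBr)cc1O[Si](C)(C)C(C)(C)C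
F3 | step 2 | hexadecyl 3-[3,4-bis(tert-butyldimethylsilyloxy)phenyl]propanoate | CCCCCCCCCCCCCCCCOC(=O)CCc1ccc(O[Si](C)(C)C(C)(C)C)c(O[Si](C)(C)C(C)(C)C)c1
F0 | step 1 | none | none
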